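## Analysis of the target

Labdane numbering is used for the target and for every intermediate. Ring A holds C1–C5 and C10, ring B holds C5–C10, and ring C is the oxocane C8–O–C15–C14–C13–C12–C11–C9.

The target 28 is a trans-decalin whose C8–C9 bond is shared with an eight-membered cyclic ether carrying a cis-13,14-epoxide. It has seven stereocentres (3S,5R,8R,9R,10S,13R,14S). The bromine at C3 is β and equatorial, and the ring fusion is 5α-H/10β-CH3. C8 carries the ether oxygen α (equatorial) and a methyl β (axial), and C9 carries C11 β (equatorial, 9α-H), so ring C is fused trans-diequatorially. The epoxide oxygen lies on the outer face of the ring C alkene from which it derives.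

The epoxide is the acid-sensitive group and belongs at the end. The bromide sits on a neopentyl carbon next to C4, so it cannot be introduced reliably by substitution and should not meet hydride reagents. The hard points are the two neighbouring quaternary carbons C4 and C10 (their β-methyls are 1,3-diaxial), the tertiary C8–O bond, the medium ring and the C3 bromide.

The strategy rests on the fusion bond C5–C10. C5 is flanked by the gem-dimethyl carbon C4, so a four-atom tether C1–C4 carrying that gem-dimethyl group can tie a C7–C10 diene to a C5=C6 dienophile. Rings A and B then close in a single cycloaddition.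

## Retrosynthetic reasoning

**28 ⇒ 27 (C13–O and C14–O).** The epoxide is removed first because it is the most labile group. This leaves the Z-oxocene 27. The forward step has to deliver oxygen to the outer face of the C13=C14 bond.

**27 ⇒ 26 (C13=C14).** Ring C is opened at its only double bond by a ring-closing metathesis transform. Cutting here turns the medium ring into two simple appendages: an O-allyl group on C8 and an isopropenyl group at the end of the C9 chain. The forward reaction must close an eight-membered ring; the trans-diequatorial (gauche) placement of the two chains on C8 and C9 helps, and the ring size enforces the Z geometry.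

**26 ⇒ 25 ⇒ 24 ⇒ 23 (C13=CH2, C13 ketal, O–C15).** The isopropenyl carbon comes from the methyl ketone 25 by methylenation, the ketone from its ketal 24, and the allyl ether from the tertiary alcohol 23. The ketal is kept until after etherification so that the strong base needed for the tertiary alkoxide never meets an enolisable ketone.

**23 ⇒ 22 ⇒ 21 ⇒ 20 ⇒ 19 (C3–H instead of C3–Br).** The C–Br bond is not disconnected as a substitution, because C3 is neopentyl. The bond formed last at C3 is instead C3–H: the alkenyl bromide 22 is hydrogenated by hydrogen-atom transfer, which leaves bromine equatorial. 22 comes from ketone 20 through enol triflate 21, and 20 from diol 19 by oxidation of the only secondary alcohol. This sequence needs a molecule free of other alkenes, which is why it is placed between the C8 chemistry and the allylation.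

**19 ⇒ 18 ⇒ 17 ⇒ 16 (C17–H, C8–O, C8=C17).** The tertiary carbinol is traced to the spiro-epoxide 18, the exocyclic alkene 17 and the C8 ketone 16. A direct methyl addition to 16 is avoided: the reagent would enter from the α-face, away from the axial C10 methyl, and give the wrong C8 epimer. Epoxidation from that same α-face followed by hydride opening at C17 gives the right one.

**16 ⇒ 15 ⇒ 14 (silyl groups, C6–S).** Ketone 16 is the desilylated, desulfonylated form of cycloadduct 14. The sulfone is removed while C8 is still an enol ether (15), so that no β-sulfonyl ketone is ever present.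

**14 ⇒ 13 (C5–C10 and C6–C7).** This is the key disconnection, a retro-Diels–Alder that opens rings A and B together and leads to the acyclic triene 13. The two bonds are cut here because C5–C10 is the fusion bond next to the gem-dimethyl carbon, and because the enol ether left at C8 is exactly the functional group needed for the tertiary ether. The forward reaction has to set C10, C5 and C6 from the single stereocentre C3 and the two alkene geometries.

**13 ⇒ 12 ⇒ 4 + 10 (O–Si, then C1–C10).** The silyloxydiene is the enol silyl ether of enone 12. The sp3–sp2 bond C1–C10 of 12 is cut to the enol triflate 4 and the terminal alkene 10 (through its borane 11). This is the most convergent cut, and it transfers the geometry of 4 to the tetrasubstituted alkene.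

**4 ⇒ 3 ⇒ 1 + 2, and 10 ⇒ 9 ⇒ 8 ⇒ 7 ⇒ 5 + 6.** Triflate 4 comes from the alkylated diketone 3, made from 1 and 2. The vinyl sulfone 10 comes from aldehyde 9 by olefination, 9 from ester 8, and 8 from the aldol 7. The aldol is disconnected at C3–C4 to acrolein 5 and the ketene acetal 6; this one asymmetric step supplies the only stereocentre that is not set by the substrate.

## Alternatives that were turned down

**Alternative 1:** Ring C is cut at C11–C12 and at O–C15, so that isoprene A3 is inserted between the C11 iodide and the C8 hydroxyl of the bicyclic iodo alcohol A2. In the forward step Pd(PPh3)4 under blue light turns the C–I bond into a C11 radical, the radical adds to the diene, and the resulting allyl–palladium species is trapped by the tertiary hydroxyl to give the Z-oxocene A1 (the same structure as 27).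

- For it: four carbons and the medium ring arrive in one step, and A1 is one epoxidation away from the target. On paper this replaces steps 19–22 of the chosen route and is clearly stronger in step economy for ring C.
- Against it: the allyl intermediate spans C13–C15, and attack of the C8 oxygen at C13 closes a six-membered ring (tetrahydropyran A4), which is kinetically much easier than eight-membered closure at C15. The oxocene also requires the less stable anti allyl geometry, since the syn form leads to an E alkene that the ring cannot hold. The nucleophile is a hindered tertiary alcohol. The secondary C3 bromide is itself open to the same light-driven palladium activation. A2 still needs a decalin synthesis that faces the same bromide problem.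
- Comparison: the chosen route is longer at this stage, but ring size and Z geometry are enforced by metathesis and do not depend on an unfavourable regiochemical choice.

**Alternative 2:** Ring B is cut at C8–C9 (together with a lactone C–O bond), giving the monocyclic keto enoate A6. In the forward step SmI2 reduces the C8 methyl ketone to a ketyl, which adds to the β-carbon C9 of the unsaturated ester; the samarium alkoxide then lactonises to the tricyclic lactone A5.

- For it: the tertiary C8–O bond, the C8 methyl and C9 are formed in one reductive step, where the chosen route spends steps 12–14. A5 belongs to a well-understood lactone class. On the C8 problem this alternative is stronger.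
- Against it: A6 is a cyclohexane with the vicinal quaternary carbons C4 and C10 and a defined C5/C10 relationship, so the hardest part of the decalin is moved into the precursor, not solved. The ketyl must attack a β-carbon attached to the quaternary C10 and deliver the trans-diequatorial oxygen/carbon pair, in competition with simple reduction of the enoate. A5 also lacks C13–C16, so ring C needs at least as many steps afterwards as in the chosen route, and the C3 bromide is no closer.
- Comparison: the chosen strategy sets C5 and C10 and closes both carbocycles in one step from acyclic material, with a single reagent-controlled stereocentre.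

**Alternative 3:** C13 with its methyl group is excised from ring C (cutting C12–C13 and C13–C14), which leads back to the seven-membered oxepanone A8. In the forward step diazoethane A9 adds to the Sc(OTf)3-activated C14 ketone and C12 migrates with loss of nitrogen, giving the α-methyl oxocanone A7; both C13 epimers would converge.

- For it: the entropic cost of closing an eight-membered ring is avoided, and migration of the alkyl carbon C12 in preference to the oxygen-bearing C15 is the electronically expected outcome. On ease of ring formation it is stronger than a direct medium-ring closure.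
- Against it: A7 is a ketone, so the 13,14-epoxide still requires regioselective enolisation towards C13 (not C15), conversion to the alkene and epoxidation, which is three or more further steps. Diazoethane brings a handling burden and the risk of double insertion. A8 needs its own ring synthesis on a hindered tertiary alcohol, and the decalin and the bromide remain unaddressed.
- Comparison: the metathesis of the chosen route places the double bond exactly at C13=C14 in the step that closes the ring, so the step count for ring C is equal or lower.

Key step: step 9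

Assumption: the sense of induction of the N-tosyl-D-valine-derived oxazaborolidinone with acrolein is taken to be the one it shows with saturated aldehydes, which corresponds to the 3S alcohol 7; if the antipode forms, N-tosyl-L-valine is used and nothing else changes.

## Route

Step 1
Reactants: 1 acetylacetone (pentane-2,4-dione); 2 2-(2-bromoethyl)-2-methyl-1,3-dioxolane
Product: 3 3-[2-(2-methyl-1,3-dioxolan-2-yl)ethyl]pentane-2,4-dione
Conditions: K2CO3, NaI (cat.), acetone, reflux (1 in excess)
Reagents that add atoms: none
Why: C-alkylation of the stabilised diketone enolate by a primary bromide (iodide-assisted SN2); excess diketone suppresses dialkylation. It brings in C11–C13 and C16 with the C13 ketone already masked.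

Step 2
Reactants: 3 3-[2-(2-methyl-1,3-dioxolan-2-yl)ethyl]pentane-2,4-dione
Product: 4 (2E)-3-[2-(2-methyl-1,3-dioxolan-2-yl)ethyl]-4-oxopent-2-en-2-yl trifluoromethanesulfonate
Conditions: Tf2O, aq. Me4NOH, hexane/PhMe, 5 °C
Reagents that add atoms: trifluoromethanesulfonic anhydride, O=S(=O)(OS(=O)(=O)C(F)(F)F)C(F)(F)F
Why: Stereoselective enol triflate formation from a β-dicarbonyl compound under non-chelating biphasic conditions; without a chelating cation the enolate should react in its dipole-minimised form, which puts the triflate trans to the remaining acetyl group (E). The diketone is symmetric, so only this geometry has to be controlled.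

Step 3
Reactants: 5 acrolein; 6 1-methoxy-2-methyl-1-(trimethylsilyloxy)prop-1-ene
Product: 7 methyl (3S)-3-hydroxy-2,2-dimethylpent-4-enoate
Conditions: N-tosyl-D-valine, BH3·THF, CH2Cl2, 0 °C to rt; then 5 and 6, −78 °C; aqueous acidic work-up
Reagents that add atoms: none
Why: Asymmetric Mukaiyama aldol addition promoted by a valine-derived oxazaborolidinone: the aldehyde is bound to boron and one carbonyl face is shielded, so the ketene acetal attacks the other face and sets C3 (S). The carbonyl carbon becomes C3, the vinyl group C1–C2 and the ketene acetal carbon the gem-dimethyl C4.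

Step 4
Reactants: 7 methyl (3S)-3-hydroxy-2,2-dimethylpent-4-enoate
Product: 8 methyl (3S)-3-[(tert-butyldimethylsilyl)oxy]-2,2-dimethylpent-4-enoate
Conditions: TBSOTf, 2,6-lutidine, CH2Cl2, 0 °C
Reagents that add atoms: tert-butyldimethylsilyl trifluoromethanesulfonate, CC(C)(C)[Si](C)(C)OS(=O)(=O)C(F)(F)F
Why: Silylation of a hindered secondary alcohol with the silyl triflate; the bulky ether is wanted later as the equatorial control element in the cycloaddition.

Step 5
Reactants: 8 methyl (3S)-3-[(tert-butyldimethylsilyl)oxy]-2,2-dimethylpent-4-enoate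
Product: 9 (3S)-3-[(tert-butyldimethylsilyl)oxy]-2,2-dimethylpent-4-enal
Conditions: i-Bu2AlH (1.1 equiv), CH2Cl2, −78 °C; potassium sodium tartrate work-up
Reagents that add atoms: none
Why: Partial reduction of an ester by i-Bu2AlH; the α-quaternary centre and the β-silyloxy group stabilise the tetrahedral aluminium hemiacetal at low temperature, so the aldehyde is released only on work-up. The aldehyde is not enolisable.

Step 6
Reactants: 9 (3S)-3-[(tert-butyldimethylsilyl)oxy]-2,2-dimethylpent-4-enal
Product: 10 tert-butyl{[(3S,5E)-4,4-dimethyl-6-(phenylsulfonyl)hexa-1,5-dien-3-yl]oxy}dimethylsilane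
Conditions: (EtO)2P(O)CH2SO2Ph, NaH, THF, 0 °C to rt
Reagents that add atoms: diethyl [(phenylsulfonyl)methyl]phosphonate, CCOP(=O)(CS(=O)(=O)c1ccccc1)OCC
Why: Horner–Wadsworth–Emmons olefination of a neopentyl aldehyde with a sulfonyl-stabilised phosphonate, which is E-selective. The quaternary C4 leaves no γ-hydrogen, so the vinyl sulfone cannot isomerise to an allyl sulfone.

Step 7
Reactants: 10 tert-butyl{[(3S,5E)-4,4-dimethyl-6-(phenylsulfonyl)hexa-1,5-dien-3-yl]oxy}dimethylsilane; 4 (2E)-3-[2-(2-methyl-1,3-dioxolan-2-yl)ethyl]-4-oxopent-2-en-2-yl trifluoromethanesulfonate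
Product: 12 (3E,7S,9E)-7-[(tert-butyldimethylsilyl)oxy]-4,8,8-trimethyl-3-[2-(2-methyl-1,3-dioxolan-2-yl)ethyl]-10-(phenylsulfonyl)deca-3,9-dien-2-one, via B-alkyl-9-borabicyclononane 11 (not isolated)
Conditions: 9-BBN, THF, 0 °C to rt; then 4, PdCl2(dppf) (5 mol %), AsPh3, aq. K3PO4, DMF, rt
Reagents that add atoms: none
Why: Anti-Markovnikov hydroboration of the monosubstituted alkene (the electrophilic borane leaves the electron-poor, disubstituted vinyl sulfone alone), then B-alkyl Suzuki–Miyaura coupling. Oxidative addition into the β-acyl enol triflate and reductive elimination go with retention, so C1 ends up trans to the acetyl group and the C10 methyl cis to it.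

Step 8
Reactants: 12 (3E,7S,9E)-7-[(tert-butyldimethylsilyl)oxy]-4,8,8-trimethyl-3-[2-(2-methyl-1,3-dioxolan-2-yl)ethyl]-10-(phenylsulfonyl)deca-3,9-dien-2-one
Product: 13 tert-butyl{[(3E,7S,9E)-7-[(tert-butyldimethylsilyl)oxy]-4,8,8-trimethyl-3-[2-(2-methyl-1,3-dioxolan-2-yl)ethyl]-10-(phenylsulfonyl)deca-1,3,9-trien-2-yl]oxy}dimethylsilane
Conditions: TBSOTf, Et3N, CH2Cl2, −78 to 0 °C
Reagents that add atoms: tert-butyldimethylsilyl trifluoromethanesulfonate, CC(C)(C)[Si](C)(C)OS(=O)(=O)C(F)(F)F
Why: Soft enolisation of an enone: the silyl-activated ketone loses a proton from the α′-methyl group (C7), the kinetically preferred site, giving the cross-conjugated 2-silyloxydiene. The C9=C10 geometry is not touched, and the amine-buffered medium spares the ketal and the vinyl sulfone.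

Step 9
Reactants: 13 tert-butyl{[(3E,7S,9E)-7-[(tert-butyldimethylsilyl)oxy]-4,8,8-trimethyl-3-[2-(2-methyl-1,3-dioxolan-2-yl)ethyl]-10-(phenylsulfonyl)deca-1,3,9-trien-2-yl]oxy}dimethylsilane
Product: 14 3β,8-bis[(tert-butyldimethylsilyl)oxy]-6α-(phenylsulfonyl)-14,15,17-trinorlabd-8-en-13-one ethylene ketal (trans-decalin, 5α-H, 10β-CH3, C8=C9 silyl enol ether)
Conditions: PhMe (0.01 M), BHT (cat.), base-washed sealed tube, 180 °C
Reagents that add atoms: none
Why: Thermal intramolecular Diels–Alder reaction of a 1,7,9-decatriene (closest known type: a 2-silyloxydiene with a terminally activated E-dienophile); it is concerted and suprafacial on both partners, the s-cis diene C7=C8–C9=C10 adding across C5=C6 to form C6–C7 and C5–C10. Ring B closes as the new cyclohexene of the [4+2] addition, and ring A closes in the same event because the C1–C4 tether folds into a chair between C10 and C5, compressed by the gem-dimethyl group at C4. C10 is set by the diene face the tether reaches, and C3 decides this: the chair with the C3 silyloxy group equatorial gives 10β-CH3 together with 3β-O. C5 follows from the endo transition state (sulfone under the diene), which keeps the quaternary C4 away from C9 and its side chain and gives the trans fusion (5α-H), whereas the exo mode would push C4 under the diene. C6 follows from the E geometry of the dienophile, so the sulfone ends up α (equatorial) and trans to C4. The tether fixes the regiochemistry, but the C8 silyloxy group polarises the diene towards C7, which must bond to the sulfone-bearing C6; the donor–acceptor pairing therefore only narrows the frontier-orbital gap and is not polarity-matched, and this, with the inward C10 methyl, is why heat is needed. The step needs endo and facial selectivity and has to outrun the 1,5-hydrogen shift from the inward methyl to C7.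

Step 10
Reactants: 14 3β,8-bis[(tert-butyldimethylsilyl)oxy]-6α-(phenylsulfonyl)-14,15,17-trinorlabd-8-en-13-one ethylene ketal
Product: 15 3β,8-bis[(tert-butyldimethylsilyl)oxy]-14,15,17-trinorlabd-8-en-13-one ethylene ketal
Conditions: 6% Na(Hg), Na2HPO4, MeOH/THF, −20 °C
Reagents that add atoms: none
Why: Reductive desulfonylation by electron transfer (C–S cleavage, then protonation at C6). It is done while C8 is still an enol ether, so no β-sulfonyl ketone forms that could lose sulfinate to a C6=C7 enone and expose C5 to vinylogous epimerisation.

Step 11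
Reactants: 15 3β,8-bis[(tert-butyldimethylsilyl)oxy]-14,15,17-trinorlabd-8-en-13-one ethylene ketal
Product: 16 3β-hydroxy-14,15,17-trinorlabdane-8,13-dione 13-ethylene ketal (5α-H, 9α-H, 10β-CH3)
Conditions: TBAF (excess), THF, 50 °C
Reagents that add atoms: none
Why: Fluoride cleaves the enol silyl ether and, on warming, the hindered C3 ether. The C8 enolate is protonated from the α-face, and the basic medium equilibrates C9, so the chain settles equatorial (9β, 9α-H).

Step 12
Reactants: 16 3β-hydroxy-14,15,17-trinorlabdane-8,13-dione 13-ethylene ketal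
Product: 17 3β-hydroxy-14,15-dinorlabd-8(17)-en-13-one ethylene ketal
Conditions: Ph3PCH3Br, KOt-Bu (excess), PhMe, 90 °C
Reagents that add atoms: methyltriphenylphosphonium bromide, C[P+](c1ccccc1)(c1ccccc1)c1ccccc1.[Br-]
Why: Wittig methylenation of the hindered C8 ketone with an excess of the unstabilised ylide; the C3 alkoxide is a spectator and C9 already has its thermodynamic configuration. This brings in C17.

Step 13
Reactants: 17 3β-hydroxy-14,15-dinorlabd-8(17)-en-13-one ethylene ketal
Product: 18 8α,17-epoxy-3β-hydroxy-14,15-dinorlabdan-13-one ethylene ketal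
Conditions: mCPBA, NaHCO3, CH2Cl2, 0 °C
Reagents that add atoms: 3-chloroperoxybenzoic acid, OOC(=O)c1cccc(Cl)c1
Why: Peracid (Prilezhaev) epoxidation of the exocyclic alkene. The axial C10 methyl shields the β-face, so oxygen is delivered from the α-face and C8 receives its oxygen α; the buffer protects the ketal.

Step 14
Reactants: 18 8α,17-epoxy-3β-hydroxy-14,15-dinorlabdan-13-one ethylene ketal
Product: 19 3β,8α-dihydroxy-14,15-dinorlabdan-13-one ethylene ketal (8β-CH3)
Conditions: LiAlH4, THF, 0 °C to rt
Reagents that add atoms: none
Why: Hydride opens the spiro-epoxide by SN2 attack at its unsubstituted carbon C17, so the C8–O bond and its configuration are kept: 8α-OH with 8β-CH3. The hydride step is placed before any C–Br bond exists.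

Step 15
Reactants: 19 3β,8α-dihydroxy-14,15-dinorlabdan-13-one ethylene ketal
Product: 20 8α-hydroxy-14,15-dinorlabdane-3,13-dione 13-ethylene ketal
Conditions: Dess–Martin periodinane, NaHCO3, CH2Cl2, rt
Reagents that add atoms: none
Why: Dess–Martin oxidation of the only secondary alcohol; the tertiary alcohol cannot be oxidised. C3 has done its work as the control element; any cycloadduct from the other diene face must have been removed before this step, because oxidation would turn it into the enantiomer of 20.

Step 16
Reactants: 20 8α-hydroxy-14,15-dinorlabdane-3,13-dione 13-ethylene ketal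
Product: 21 8α-hydroxy-13-oxo-14,15-dinorlabd-2-en-3-yl trifluoromethanesulfonate 13-ethylene ketal
Conditions: KHMDS (2.3 equiv), PhNTf2, THF, −78 to 0 °C
Reagents that add atoms: N-phenylbis(trifluoromethanesulfonimide), O=S(=O)(N(c1ccccc1)S(=O)(=O)C(F)(F)F)C(F)(F)F
Why: The C3 ketone can enolise only towards C2 because C4 is quaternary; the potassium enolate is O-triflated. The second equivalent of base holds the tertiary alcohol as an alkoxide that is too hindered to be sulfonylated.

Step 17
Reactants: 21 8α-hydroxy-13-oxo-14,15-dinorlabd-2-en-3-yl trifluoromethanesulfonate 13-ethylene ketal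
Product: 22 3-bromo-8α-hydroxy-14,15-dinorlabd-2-en-13-one ethylene ketal
Conditions: Ni(OAc)2·4H2O (10 mol %), 1,5-cyclooctadiene, Zn (20 mol %), LiBr, DMA/THF, rt
Reagents that add atoms: lithium bromide, [Li+].[Br-]
Why: Nickel-catalysed conversion of an enol triflate into an alkenyl bromide (oxidative addition to zerovalent nickel, triflate/bromide exchange, C–Br reductive elimination). It runs at room temperature and tolerates the free tertiary alcohol and the ketal, which a phosphorus–bromine reagent on the ketone would not.

Step 18
Reactants: 22 3-bromo-8α-hydroxy-14,15-dinorlabd-2-en-13-one ethylene ketal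
Product: 23 3β-bromo-8α-hydroxy-14,15-dinorlabdan-13-one ethylene ketal
Conditions: Mn(dpm)3 (10 mol %), PhSiH3, t-BuOOH, i-PrOH, rt
Reagents that add atoms: none
Why: Hydrogen-atom-transfer hydrogenation of an alkenyl halide: the manganese hydride gives a hydrogen atom to C2 and leaves the bromine-stabilised C3 radical. That radical takes its second hydrogen axially from the α-face, because the β-face is blocked by the axial 4β-methyl, so bromine stays equatorial (3β). The C–Br bond is not hydrogenolysed under these radical conditions as it would be on palladium.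

Step 19
Reactants: 23 3β-bromo-8α-hydroxy-14,15-dinorlabdan-13-one ethylene ketal
Product: 24 3β-bromo-8α-(prop-2-en-1-yloxy)-14,15-dinorlabdan-13-one ethylene ketal
Conditions: KH, allyl bromide, 18-crown-6 (cat.), THF, 0 °C to rt
Reagents that add atoms: allyl bromide, C=CCBr
Why: Williamson etherification of the potassium alkoxide of the tertiary alcohol with a reactive allylic halide. The equatorial neopentyl bromide has no antiperiplanar hydrogen and cannot be displaced, so it should survive the base, and the ketal keeps the C13 ketone from being enolised.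

Step 20
Reactants: 24 3β-bromo-8α-(prop-2-en-1-yloxy)-14,15-dinorlabdan-13-one ethylene ketal
Product: 25 3β-bromo-8α-(prop-2-en-1-yloxy)-14,15-dinorlabdan-13-one
Conditions: PPTS, acetone/H2O, 50 °C
Reagents that add atoms: water, O
Why: Mild acid-catalysed hydrolysis (transketalisation) of the dioxolane; the tertiary allyl ether and the bromide do not ionise under these conditions.

Step 21
Reactants: 25 3β-bromo-8α-(prop-2-en-1-yloxy)-14,15-dinorlabdan-13-one
Product: 26 3β-bromo-13-methylidene-8α-(prop-2-en-1-yloxy)-14,15-dinorlabdane
Conditions: Ph3PCH3Br, KOt-Bu, THF, 0 °C to rt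
Reagents that add atoms: methyltriphenylphosphonium bromide, C[P+](c1ccccc1)(c1ccccc1)c1ccccc1.[Br-]
Why: Wittig methylenation of an unhindered methyl ketone; it supplies the 1,1-disubstituted alkene whose internal carbon is C13.

Step 22
Reactants: 26 3β-bromo-13-methylidene-8α-(prop-2-en-1-yloxy)-14,15-dinorlabdane
Product: 27 (13Z)-3β-bromo-8α,15-epoxylabd-13-ene (oxocene; 5α-H, 9α-H, 10β-CH3)
Conditions: second-generation Grubbs catalyst (H2IMes)(PCy3)Cl2Ru=CHPh (10 mol %), PhMe (2 mM), 80 °C
Reagents that add atoms: none
Why: Ring-closing metathesis: the catalyst loads onto the allyl ether and closes onto the 1,1-disubstituted alkene to give the trisubstituted C13=C14 bond. The trans-diequatorial chains on C8 and C9 are gauche and pre-organised for the eight-membered ring, and the ring allows only the Z alkene.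

Step 23
Reactants: 27 (13Z)-3β-bromo-8α,15-epoxylabd-13-ene
Product: 28 (13R,14S)-3β-bromo-8α,15:13,14-diepoxylabdane (the target, 3S,5R,8R,9R,10S,13R,14S)
Conditions: mCPBA, NaHCO3, CH2Cl2, 0 °C
Reagents that add atoms: 3-chloroperoxybenzoic acid, OOC(=O)c1cccc(Cl)c1
Why: Peracid epoxidation of the trisubstituted ring alkene, stereospecifically cis. In the staggered boat-chair conformer of ring C (O–C15 anti to the axial C8 methyl, C12 anti to C10) the alkene lies below the decalin with its inner face against H-9α, so the peracid should attack the outer face, which corresponds to 13R,14S.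

## Compound list

1 | acetylacetone (pentane-2,4-dione) | CC(=O)CC(C)=O | starting material
2 | 2-(2-bromoethyl)-2-methyl-1,3-dioxolane | CC1(CCBr)OCCO1 | starting material
3 | 3-[2-(2-methyl-1,3-dioxolan-2-yl)ethyl]pentane-2,4-dione | CC(=O)C(CCC1(C)OCCO1)C(C)=O | intermediate
4 | (2E)-3-[2-(2-methyl-1,3-dioxolan-2-yl)ethyl]-4-oxopent-2-en-2-yl trifluoromethanesulfonate | C/C(OS(=O)(=O)C(F)(F)F)=C(/CCC1(C)OCCO1)C(C)=O | intermediate
5 | acrolein | C=CC=O | starting material
6 | 1-methoxy-2-methyl-1-(trimethylsilyloxy)prop-1-ene | COC(O[Si](C)(C)C)=C(C)C | starting material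
7 | methyl (3S)-3-hydroxy-2,2-dimethylpent-4-enoate | C=C[C@H](O)C(C)(C)C(=O)OC | intermediate
8 | methyl (3S)-3-[(tert-butyldimethylsilyl)oxy]-2,2-dimethylpent-4-enoate | C=C[C@H](O[Si](C)(C)C(C)(C)C)C(C)(C)C(=O)OC | intermediate
9 | (3S)-3-[(tert-butyldimethylsilyl)oxy]-2,2-dimethylpent-4-enal | C=C[C@H](O[Si](C)(C)C(C)(C)C)C(C)(C)C=O | intermediate
10 | tert-butyl{[(3S,5E)-4,4-dimethyl-6-(phenylsulfonyl)hexa-1,5-dien-3-yl]oxy}dimethylsilane | C=C[C@H](O[Si](C)(C)C(C)(C)C)C(C)(C)/C=C/S(=O)(=O)c1ccccc1 | intermediate
11 | 9-[(3S,5E)-3-[(tert-butyldimethylsilyl)oxy]-4,4-dimethyl-6-(phenylsulfonyl)hex-5-en-1-yl]-9-borabicyclo[3.3.1]nonane | CC(C)(C)[Si](C)(C)O[C@@H](CCB1C2CCCC1CCC2)C(C)(C)/C=C/S(=O)(=O)c1ccccc1 | intermediate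
12 | (3E,7S,9E)-7-[(tert-butyldimethylsilyl)oxy]-4,8,8-trimethyl-3-[2-(2-methyl-1,3-dioxolan-2-yl)ethyl]-10-(phenylsulfonyl)deca-3,9-dien-2-one | CC(=O)/C(CCC1(C)OCCO1)=C(\C)CC[C@H](O[Si](C)(C)C(C)(C)C)C(C)(C)/C=C/S(=O)(=O)c1ccccc1 | intermediate
13 | tert-butyl{[(3E,7S,9E)-7-[(tert-butyldimethylsilyl)oxy]-4,8,8-trimethyl-3-[2-(2-methyl-1,3-dioxolan-2-yl)ethyl]-10-(phenylsulfonyl)deca-1,3,9-trien-2-yl]oxy}dimethylsilane | C=C(O[Si](C)(C)C(C)(C)C)/C(CCC1(C)OCCO1)=C(\C)CC[C@H](O[Si](C)(C)C(C)(C)C)C(C)(C)/C=C/S(=O)(=O)c1ccccc1 | intermediate
14 | 3β,8-bis[(tert-butyldimethylsilyl)oxy]-6α-(phenylsulfonyl)-14,15,17-trinorlabd-8-en-13-one ethylene ketal (5α-H, 10β-CH3) | CC1(C)[C@@H](O[Si](C)(C)C(C)(C)C)CC[C@]2(C)C(CCC3(C)OCCO3)=C(O[Si](C)(C)C(C)(C)C)C[C@H](S(=O)(=O)c3ccccc3)[C@@H]12 | intermediate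
15 | 3β,8-bis[(tert-butyldimethylsilyl)oxy]-14,15,17-trinorlabd-8-en-13-one ethylene ketal | CC1(C)[C@@H](O[Si](C)(C)C(C)(C)C)CC[C@]2(C)C(CCC3(C)OCCO3)=C(O[Si](C)(C)C(C)(C)C)CC[C@@H]12 | intermediate
16 | 3β-hydroxy-14,15,17-trinorlabdane-8,13-dione 13-ethylene ketal (5α-H, 9α-H, 10β-CH3) | CC1(C)[C@@H](O)CC[C@]2(C)[C@@H](CCC3(C)OCCO3)C(=O)CC[C@@H]12 | intermediate
17 | 3β-hydroxy-14,15-dinorlabd-8(17)-en-13-one ethylene ketal | CC1(C)[C@@H](O)CC[C@]2(C)[C@@H](CCC3(C)OCCO3)C(=C)CC[C@@H]12 | intermediate
18 | 8α,17-epoxy-3β-hydroxy-14,15-dinorlabdan-13-one ethylene ketal | CC1(C)[C@@H](O)CC[C@]2(C)[C@@H](CCC3(C)OCCO3)[C@@]4(CO4)CC[C@@H]12 | intermediate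
19 | 3β,8α-dihydroxy-14,15-dinorlabdan-13-one ethylene ketal (8β-CH3) | CC1(C)[C@@H](O)CC[C@]2(C)[C@@H](CCC3(C)OCCO3)[C@](C)(O)CC[C@@H]12 | intermediate
20 | 8α-hydroxy-14,15-dinorlabdane-3,13-dione 13-ethylene ketal | CC1(C)C(=O)CC[C@]2(C)[C@@H](CCC3(C)OCCO3)[C@](C)(O)CC[C@@H]12 | intermediate
21 | 8α-hydroxy-13-oxo-14,15-dinorlabd-2-en-3-yl trifluoromethanesulfonate 13-ethylene ketal | CC1(C)C(OS(=O)(=O)C(F)(F)F)=CC[C@]2(C)[C@@H](CCC3(C)OCCO3)[C@](C)(O)CC[C@@H]12 | intermediate
22 | 3-bromo-8α-hydroxy-14,15-dinorlabd-2-en-13-one ethylene ketal | CC1(C)C(Br)=CC[C@]2(C)[C@@H](CCC3(C)OCCO3)[C@](C)(O)CC[C@@H]12 | intermediate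
23 | 3β-bromo-8α-hydroxy-14,15-dinorlabdan-13-one ethylene ketal | CC1(C)[C@@H](Br)CC[C@]2(C)[C@@H](CCC3(C)OCCO3)[C@](C)(O)CC[C@@H]12 | intermediate
24 | 3β-bromo-8α-(prop-2-en-1-yloxy)-14,15-dinorlabdan-13-one ethylene ketal | CC1(C)[C@@H](Br)CC[C@]2(C)[C@@H](CCC3(C)OCCO3)[C@](C)(OCC=C)CC[C@@H]12 | intermediate
25 | 3β-bromo-8α-(prop-2-en-1-yloxy)-14,15-dinorlabdan-13-one | CC1(C)[C@@H](Br)CC[C@]2(C)[C@@H](CCC(C)=O)[C@](C)(OCC=C)CC[C@@H]12 | intermediate
26 | 3β-bromo-13-methylidene-8α-(prop-2-en-1-yloxy)-14,15-dinorlabdane | CC1(C)[C@@H](Br)CC[C@]2(C)[C@@H](CCC(C)=C)[C@](C)(OCC=C)CC[C@@H]12 | intermediate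
27 | (13Z)-3β-bromo-8α,15-epoxylabd-13-ene | CC1(C)[C@@H](Br)CC[C@]2(C)[C@H]3CC/C(C)=C\CO[C@]3(C)CC[C@@H]12 | intermediate
28 | (13R,14S)-3β-bromo-8α,15:13,14-diepoxylabdane (CNP0311742.2) | CC1(C)[C@@H](Br)CC[C@]2(C)[C@H]3CC[C@@]4(C)O[C@H]4CO[C@]3(C)CC[C@@H]12 | target

## Step count and the least certain steps

Total: 23 steps. Longest linear sequence: 21 steps (steps 3–23, from 5 and 6); the two-step branch from 1 and 2 joins at step 7.

**Step 9 (key step).** The most likely failure is loss of endo control at the temperature the inward C10 methyl demands, so that the cis-fused isomer forms beside 14. The trans transition state has to build up the 1,3-diaxial contact between the 4β-methyl and the C10 methyl, and a sulfone has only a weak endo preference. The same forcing conditions allow the 1,5-hydrogen shift from the inward methyl to C7, which consumes the diene, and the facial bias from the single C3 substituent next to a gem-dimethyl group may be modest.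

Fallback, from 13 back to 16: the sulfone is turned into a handle for thermodynamic control of the ring fusion. The cycloaddition is run as before and the fusion isomers are not separated; the mixture contains 14 and its C5,C6-epimer, the cis-fused adduct 3β,8-bis[(tert-butyldimethylsilyl)oxy]-6β-(phenylsulfonyl)-5β-14,15,17-trinorlabd-8-en-13-one ethylene ketal F1. Treatment with TBAF and then DBU (PhMe, 80 °C) unmasks the β-sulfonyl ketone, which loses benzenesulfinate to the C6=C7 enone. The γ-position of that enone is C5, so both isomers equilibrate through the dienolate to the trans-fused enone 3β-hydroxy-14,15,17-trinorlabd-6-ene-8,13-dione 13-ethylene ketal F2. Hydrogenation (H2, Pd/C, EtOAc) then gives 16. This corrects C5 only; an adduct from the other diene face still has to be separated.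

**Step 2.** The risk is erosion of the E:Z ratio: a diketone enolate chelates readily, and any cation-bound fraction is triflated to the Z isomer. The β-acyl alkenyl–palladium intermediate of step 7 could also isomerise. A Z triflate would place the tether cis to C8 and make the diene useless.

Fallback, from 2 back to 12: the geometry is set on a β-keto ester, the substrate class on which stereocomplementary enol sulfonylation is best established. Methyl acetoacetate (COC(=O)CC(C)=O) is alkylated with 2 to methyl 2-acetyl-4-(2-methyl-1,3-dioxolan-2-yl)butanoate F3. F3 is converted under the same non-chelating conditions into methyl (2E)-2-[2-(2-methyl-1,3-dioxolan-2-yl)ethyl]-3-{[(trifluoromethyl)sulfonyl]oxy}but-2-enoate F4. F4 is coupled with borane 11 as in step 7 to the tetrasubstituted enoate methyl (2E,6S,8E)-6-[(tert-butyldimethylsilyl)oxy]-3,7,7-trimethyl-2-[2-(2-methyl-1,3-dioxolan-2-yl)ethyl]-9-(phenylsulfonyl)nona-2,8-dienoate F5. Tebbe methylenation of the ester with Cp2Ti(μ-CH2)(μ-Cl)AlMe2 gives the 2-methoxydiene tert-butyl{[(3S,7E,1E)-6,8-dimethyl-substituted analogue of 13 with OCH3 in place of the enol silyl ether]}, that is (3E,7S,9E)-7-[(tert-butyldimethylsilyl)oxy]-2-methoxy-4,8,8-trimethyl-3-[2-(2-methyl-1,3-dioxolan-2-yl)ethyl]-10-(phenylsulfonyl)deca-1,3,9-triene F6. Brief treatment with oxalic acid in wet THF hydrolyses the enol ether much faster than the dioxolane and returns enone 12.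

**Step 18.** What may go wrong is loss of bromine. Hydrogen delivery to C3 instead of C2 gives a β-bromo radical that ejects a bromine atom, and the α-bromo radical next to the quaternary C4 is slow to be quenched. A second risk is hydrogen delivery from the β-face, which would give the axial bromide.

Fallback, from 20 back to 23: the ketone is reduced from the less hindered face with KBH(s-Bu)3 (THF, −78 °C) to the axial alcohol 3α,8α-dihydroxy-14,15-dinorlabdan-13-one ethylene ketal F7. F7 is then brominated with inversion under Appel conditions (PPh3, CBr4, CH2Cl2) to give 23. This is known chemistry but a substitution at a neopentyl carbon, so it is slow and prone to methyl migration and elimination, and the tertiary alcohol may need temporary silylation; it is the reserve, not the first choice.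

**Step 23.** The risk is poor facial selectivity: the prediction rests on one conformer of ring C, and a second populated conformer would expose the other face of the alkene.

Fallback, from 27 back to 28: oxygen is delivered to the face opposite to the one an electrophile attacks. NBS in aqueous THF forms the bromonium ion on the accessible face; water opens it at the more substituted C13 from the other side and gives the bromohydrin (13R,14R)-3β,14-dibromo-8α,15-epoxylabdan-13-ol F8. K2CO3 in MeOH closes F8 to the epoxide with inversion at C14. This is used only if the direct epoxidation of step 23 favours the 13S,14R isomer.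

## Further compounds

F1 | step 9 | 3β,8-bis[(tert-butyldimethylsilyl)oxy]-6β-(phenylsulfonyl)-5β-14,15,17-trinorlabd-8-en-13-one ethylene ketal (cis-fused adduct) | CC1(C)[C@@H](O[Si](C)(C)C(C)(C)C)CC[C@]2(C)C(CCC3(C)OCCO3)=C(O[Si](C)(C)C(C)(C)C)C[C@@H](S(=O)(=O)c3ccccc3)[C@H]12
F2 | step 9 | 3β-hydroxy-14,15,17-trinorlabd-6-ene-8,13-dione 13-ethylene ketal (5α-H, 9α-H, 10β-CH3) | CC1(C)[C@@H](O)CC[C@]2(C)[C@@H](CCC3(C)OCCO3)C(=O)C=C[C@@H]12
F3 | step 2 | methyl 2-acetyl-4-(2-methyl-1,3-dioxolan-2-yl)butanoate | COC(=O)C(CCC1(C)OCCO1)C(C)=O
F4 | step 2 | methyl (2E)-2-[2-(2-methyl-1,3-dioxolan-2-yl)ethyl]-3-{[(trifluoromethyl)sulfonyl]oxy}but-2-enoate | C/C(OS(=O)(=O)C(F)(F)F)=C(/CCC1(C)OCCO1)C(=O)OC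
F5 | step 2 | methyl (2E,6S,8E)-6-[(tert-butyldimethylsilyl)oxy]-3,7,7-trimethyl-2-[2-(2-methyl-1,3-dioxolan-2-yl)ethyl]-9-(phenylsulfonyl)nona-2,8-dienoate | COC(=O)/C(CCC1(C)OCCO1)=C(\C)CC[C@H](O[Si](C)(C)C(C)(C)C)C(C)(C)/C=C/S(=O)(=O)c1ccccc1
F6 | step 2 | (3E,7S,9E)-7-[(tert-butyldimethylsilyl)oxy]-2-methoxy-4,8,8-trimethyl-3-[2-(2-methyl-1,3-dioxolan-2-yl)ethyl]-10-(phenylsulfonyl)deca-1,3,9-triene | C=C(OC)/C(CCC1(C)OCCO1)=C(\C)CC[C@H](O[Si](C)(C)C(C)(C)C)C(C)(C)/C=C/S(=O)(=O)c1ccccc1
F7 | step 18 | 3α,8α-dihydroxy-14,15-dinorlabdan-13-one ethylene ketal | CC1(C)[C@H](O)CC[C@]2(C)[C@@H](CCC3(C)OCCO3)[C@](C)(O)CC[C@@H]12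
F8 | step 23 | (13R,14R)-3β,14-dibromo-8α,15-epoxylabdan-13-ol | CC1(C)[C@@H](Br)CC[C@]2(C)[C@H]3CC[C@@](C)(O)[C@H](Br)CO[C@]3(C)CC[C@@H]12
A1 | alternative 1 | (13Z)-3β-bromo-8α,15-epoxylabd-13-ene (Z-oxocene, same structure as 27) | CC1(C)[C@@H](Br)CC[C@]2(C)[C@H]3CC/C(C)=C\CO[C@]3(C)CC[C@@H]12
A2 | alternative 1 | 3β-bromo-11-iodo-12,13,14,15,16-pentanorlabdan-8α-ol (iodo alcohol) | CC1(C)[C@@H](Br)CC[C@]2(C)[C@@H](CI)[C@](C)(O)CC[C@@H]12
A3 | alternative 1 | isoprene | C=CC(C)=C
A4 | alternative 1 | 3β-bromo-8α,13-epoxylabd-14-ene (tetrahydropyran from six-membered closure, C13 undefined) | CC1(C)[C@@H](Br)CC[C@]2(C)[C@H]3CCC(C)(C=C)O[C@]3(C)CC[C@@H]12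
A5 | alternative 2 | 3β-[(tert-butyldimethylsilyl)oxy]-13,14,15,16-tetranorlabdano-12,8α-lactone (tricyclic trans-lactone) | CC1(C)[C@@H](O[Si](C)(C)C(C)(C)C)CC[C@]2(C)[C@H]3CC(=O)O[C@]3(C)CC[C@@H]12
A6 | alternative 2 | methyl (2E)-3-[(1R,2R,4S)-4-[(tert-butyldimethylsilyl)oxy]-1,3,3-trimethyl-2-(3-oxobutyl)cyclohexyl]prop-2-enoate (monocyclic keto enoate; ring A with C10 bearing the enoate and C5 the oxobutyl chain) | CC1(C)[C@@H](O[Si](C)(C)C(C)(C)C)CC[C@](C)(/C=C/C(=O)OC)[C@H]1CCC(C)=O
A7 | alternative 3 | 3β-bromo-8α,15-epoxylabdan-14-one (α-methyl oxocanone, one C13 epimer) | CC1(C)[C@@H](Br)CC[C@]2(C)[C@H]3CC[C@H](C)C(=O)CO[C@]3(C)CC[C@@H]12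
A8 | alternative 3 | 3β-bromo-8α,15-epoxy-13,16-dinorlabdan-14-one (oxepanone, C12 bonded to C14) | CC1(C)[C@@H](Br)CC[C@]2(C)[C@H]3CCC(=O)CO[C@]3(C)CC[C@@H]12
A9 | alternative 3 | diazoethane | CC=[N+]=[N-]
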